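**Retrosynthetic overview**
- The target comes from a bis-benzyl-protected sodium sulfate: sulfation of a side-chain primary alcohol made by hydroboration of a 5-allyl group, then one hydrogenolysis of both benzyl ethers.
- The dihydrofuran ring is the only ring made (both benzene rings are bought). It closes by acid-mediated attack of an ortho-phenol on the benzylic carbinol of a 1,2-diarylpropane-1,3-diol, trans to the C3 substituent.
- The C2–C3 bond comes from an intermolecular Evans boron syn-aldol between an arylacetyl (S)-4-benzyloxazolidinone and O-benzylvanillin. The auxiliary fixes C3 and is then removed with LiBH4.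
- The arylacetyl imide comes from eugenol: ortho-formylation, O-allyl protection, one-carbon homologation (Wittig, hydrolysis, Pinnick) and N-acylation.

Assumption: the target is wanted as the free hydrogen sulfate exactly as drawn; it is carried as its sodium salt and protonated in the last operation.

**Route**

Step 1
Reactants: 1 eugenol (4-allyl-2-methoxyphenol)
Product: 2 5-allyl-2-hydroxy-3-methoxybenzaldehyde
Conditions: MgCl2 (anhydrous), Et3N, (CH2O)n, MeCN, reflux; aq HCl work-up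
Reagents that add atoms: paraformaldehyde (formaldehyde unit), C=O
Why: Casnati–Skattebøl ortho-formylation, in which the magnesium phenoxide delivers formaldehyde to the only free ortho position and a second formaldehyde oxidises the benzylic alkoxide to the aldehyde.

Step 2
Reactants: 2 5-allyl-2-hydroxy-3-methoxybenzaldehyde
Product: 3 5-allyl-2-(allyloxy)-3-methoxybenzaldehyde
Conditions: allyl bromide, K2CO3, DMF, rt → 50 °C
Reagents that add atoms: allyl bromide, C=CCBr
Why: Williamson ether synthesis on the acidic salicylaldehyde phenol gives an O-allyl group that withstands base, hydride and boron triflate and is later removed without touching benzyl ethers or the C-allyl group.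

Step 3
Reactants: 3 5-allyl-2-(allyloxy)-3-methoxybenzaldehyde
Product: 4 5-allyl-2-(allyloxy)-1-methoxy-3-(2-methoxyvinyl)benzene (E/Z mixture)
Conditions: Ph3P(CH2OMe)Cl (1.3 equiv), KOtBu (1.2 equiv), THF, 0 °C → rt
Reagents that add atoms: (methoxymethyl)triphenylphosphonium chloride, COC[P+](c1ccccc1)(c1ccccc1)c1ccccc1.[Cl-]
Why: Wittig olefination with the methoxymethylene ylide adds the one carbon needed, and keeping the salt in excess over the base avoids allyl-to-propenyl isomerisation.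

Step 4
Reactants: 4 5-allyl-2-(allyloxy)-1-methoxy-3-(2-methoxyvinyl)benzene
Product: 6 2-[5-allyl-2-(allyloxy)-3-methoxyphenyl]acetic acid, via arylacetaldehyde 5 (not isolated)
Conditions: 2 M HCl, THF, 50 °C; extract; then NaClO2, NaH2PO4, 2-methyl-2-butene, t-BuOH/H2O, 0 °C → rt
Reagents that add atoms: water, O; sodium chlorite, [Na+].[O-]Cl=O
Why: Enol ether hydrolysis followed directly by Pinnick oxidation converts the sensitive arylacetaldehyde to the acid, with 2-methyl-2-butene scavenging HOCl so the alkenes and the electron-rich ring are not chlorinated.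

Step 5
Reactants: 6 2-[5-allyl-2-(allyloxy)-3-methoxyphenyl]acetic acid; 7 (S)-4-benzyl-1,3-oxazolidin-2-one
Product: 9 (S)-3-{2-[5-allyl-2-(allyloxy)-3-methoxyphenyl]acetyl}-4-benzyl-1,3-oxazolidin-2-one, via mixed pivalic anhydride 8 (not isolated)
Conditions: PivCl, Et3N, THF, −20 °C; then LiCl, 7, −20 °C → rt
Reagents that add atoms: none
Why: N-acylation through the mixed pivalic anhydride, where LiCl/Et3N activates the oxazolidinone and attack occurs at the less hindered arylacetyl carbonyl.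

Step 6
Reactants: 9 (S)-3-{2-[5-allyl-2-(allyloxy)-3-methoxyphenyl]acetyl}-4-benzyl-1,3-oxazolidin-2-one; 10 4-(benzyloxy)-3-methoxybenzaldehyde (O-benzylvanillin)
Product: 13 (S)-4-benzyl-3-[(2S,3S)-2-[5-allyl-2-(allyloxy)-3-methoxyphenyl]-3-[4-(benzyloxy)-3-methoxyphenyl]-3-hydroxypropanoyl]-1,3-oxazolidin-2-one, via boron enolate 11 (not isolated), via boron aldolate 12 (not isolated)
Conditions: Bu2BOTf, iPr2NEt, CH2Cl2, 0 °C; then 10, −78 → 0 °C; pH 7 phosphate buffer, MeOH, 30% H2O2, 0 °C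
Reagents that add atoms: none
Why: Evans boron syn-aldol, in which the Z-dibutylboron enolate adds through a chair Zimmerman–Traxler transition state on the face away from the benzyl group of the (S)-auxiliary, forming the future C2–C3 bond and setting the α-carbon (future ring C3) and the carbinol carbon both as S (2,3-syn).

Step 7
Reactants: 13 the syn-aldol adduct
Product: 14 (1S,2R)-2-[5-allyl-2-(allyloxy)-3-methoxyphenyl]-1-[4-(benzyloxy)-3-methoxyphenyl]propane-1,3-diol
Conditions: LiBH4, H2O (1 equiv), Et2O/THF, 0 °C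
Reagents that add atoms: none
Why: Reductive cleavage of the N-acyl oxazolidinone at the exocyclic carbonyl gives the primary alcohol without epimerising the α-centre (its descriptor changes from S to R only through CIP priorities) and returns the auxiliary.

Step 8
Reactants: 14 (1S,2R)-2-[5-allyl-2-(allyloxy)-3-methoxyphenyl]-1-[4-(benzyloxy)-3-methoxyphenyl]propane-1,3-diol
Product: 15 (1S,2R)-2-(5-allyl-2-hydroxy-3-methoxyphenyl)-1-[4-(benzyloxy)-3-methoxyphenyl]propane-1,3-diol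
Conditions: Pd(PPh3)4 (5 mol %), morpholine (10 equiv), THF, rt
Reagents that add atoms: none
Why: Tsuji–Trost-type deallylation, in which zerovalent palladium ionises only the aryl allyl ether (phenoxide leaving group) and morpholine traps the π-allyl complex, while the C-allyl group and the benzyl ether have no leaving group.

Step 9
Reactants: 15 (1S,2R)-2-(5-allyl-2-hydroxy-3-methoxyphenyl)-1-[4-(benzyloxy)-3-methoxyphenyl]propane-1,3-diol
Product: 16 [(2S,3R)-5-allyl-2-[4-(benzyloxy)-3-methoxyphenyl]-7-methoxy-2,3-dihydro-1-benzofuran-3-yl]methanol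
Conditions: TsOH·H2O (10 mol %), CH2Cl2 (0.02 M), 0 °C → rt
Reagents that add atoms: none
Why: Acid-catalysed SN1 cycloetherification, in which the p-benzyloxy-stabilised benzylic cation is captured by the ortho-phenol in a five-membered closure (the primary alcohol could only give an oxetane) and the fixed C3 centre directs the aryl group trans under reversible conditions, so C2 becomes S.

Step 10
Reactants: 16 [(2S,3R)-5-allyl-2-[4-(benzyloxy)-3-methoxyphenyl]-7-methoxy-2,3-dihydro-1-benzofuran-3-yl]methanol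
Product: 17 (2S,3R)-5-allyl-3-[(benzyloxy)methyl]-2-[4-(benzyloxy)-3-methoxyphenyl]-7-methoxy-2,3-dihydro-1-benzofuran
Conditions: NaH, BnBr, Bu4NI (cat.), THF/DMF, 0 °C → rt
Reagents that add atoms: benzyl bromide, BrCc1ccccc1
Why: Williamson benzylation of the only free hydroxyl masks the ring CH2OH so that the alcohol made next is the only site open to sulfation.

Step 11
Reactants: 17 (2S,3R)-5-allyl-3-[(benzyloxy)methyl]-2-[4-(benzyloxy)-3-methoxyphenyl]-7-methoxy-2,3-dihydro-1-benzofuran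
Product: 19 3-[(2S,3R)-3-[(benzyloxy)methyl]-2-[4-(benzyloxy)-3-methoxyphenyl]-7-methoxy-2,3-dihydro-1-benzofuran-5-yl]propan-1-ol, via B-alkyl-9-BBN adduct 18 (not isolated)
Conditions: 9-BBN, THF, 0 °C → rt; then 3 M NaOH, 30% H2O2, 0 °C → rt
Reagents that add atoms: hydrogen peroxide, OO
Why: Brown hydroboration–oxidation with the bulky 9-BBN places boron on the terminal carbon of the allyl group, giving the 3-hydroxypropyl chain with anti-Markovnikov selectivity.

Step 12
Reactants: 19 3-[(2S,3R)-3-[(benzyloxy)methyl]-2-[4-(benzyloxy)-3-methoxyphenyl]-7-methoxy-2,3-dihydro-1-benzofuran-5-yl]propan-1-ol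
Product: 21 sodium 3-[(2S,3R)-3-[(benzyloxy)methyl]-2-[4-(benzyloxy)-3-methoxyphenyl]-7-methoxy-2,3-dihydro-1-benzofuran-5-yl]propyl sulfate, via pyridinium sulfate 20 (not isolated)
Conditions: SO3·pyridine (3 equiv), pyridine, rt; then aq NaHCO3, C18 chromatography
Reagents that add atoms: sulfur trioxide pyridine complex, [O-]S(=O)(=O)[n+]1ccccc1; sodium hydrogen carbonate, [Na+].OC([O-])=O
Why: O-sulfation of the single free primary alcohol with SO3·pyridine is clean, and exchange to the sodium salt removes pyridine, which would poison the catalyst of the last step.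

Step 13
Reactants: 21 sodium 3-[(2S,3R)-3-[(benzyloxy)methyl]-2-[4-(benzyloxy)-3-methoxyphenyl]-7-methoxy-2,3-dihydro-1-benzofuran-5-yl]propyl sulfate
Product: 23 3-[(2S,3R)-2-(4-hydroxy-3-methoxyphenyl)-3-(hydroxymethyl)-7-methoxy-2,3-dihydro-1-benzofuran-5-yl]propyl hydrogen sulfate, via sodium salt 22 (not isolated)
Conditions: H2 (1 atm), 10% Pd/C, MeOH/H2O, rt, monitored closely; filter; then 0.1 M HCl (1.0 equiv), 0 °C, C18 desalting, lyophilise
Reagents that add atoms: none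
Why: Catalytic hydrogenolysis removes the phenolic and the primary alkyl benzyl ether while the sulfate monoester anion and, at 1 atm and room temperature, the hindered ring benzylic C–O bond survive; cold stoichiometric acid then gives the free hydrogen sulfate without touching either stereocentre.

**Compound list**

1 | eugenol (4-allyl-2-methoxyphenol) | C=CCc1ccc(O)c(OC)c1 | starting material
2 | 5-allyl-2-hydroxy-3-methoxybenzaldehyde | C=CCc1cc(C=O)c(O)c(OC)c1 | intermediate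
3 | 5-allyl-2-(allyloxy)-3-methoxybenzaldehyde | C=CCOc1c(C=O)cc(CC=C)cc1OC | intermediate
4 | 5-allyl-2-(allyloxy)-1-methoxy-3-(2-methoxyvinyl)benzene (E/Z mixture) | C=CCOc1c(C=COC)cc(CC=C)cc1OC | intermediate
5 | 2-[5-allyl-2-(allyloxy)-3-methoxyphenyl]acetaldehyde (not isolated) | C=CCOc1c(CC=O)cc(CC=C)cc1OC | intermediate
6 | 2-[5-allyl-2-(allyloxy)-3-methoxyphenyl]acetic acid | C=CCOc1c(CC(=O)O)cc(CC=C)cc1OC | intermediate
7 | (S)-4-benzyl-1,3-oxazolidin-2-one | O=C1N[C@@H](Cc2ccccc2)CO1 | starting material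
8 | mixed anhydride of 6 and pivalic acid (not isolated) | C=CCOc1c(CC(=O)OC(=O)C(C)(C)C)cc(CC=C)cc1OC | intermediate
9 | (S)-3-{2-[5-allyl-2-(allyloxy)-3-methoxyphenyl]acetyl}-4-benzyl-1,3-oxazolidin-2-one | C=CCOc1c(CC(=O)N2[C@@H](Cc3ccccc3)COC2=O)cc(CC=C)cc1OC | intermediate
10 | 4-(benzyloxy)-3-methoxybenzaldehyde (O-benzylvanillin) | COc1cc(C=O)ccc1OCc1ccccc1 | starting material
11 | (Z)-dibutylboron enolate of 9 (not isolated) | CCCCB(CCCC)O/C(=C\c1cc(CC=C)cc(OC)c1OCC=C)N1[C@@H](Cc2ccccc2)COC1=O | intermediate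
12 | O-dibutylboryl aldolate of 13 (not isolated) | O=C(N1[C@@H](Cc2ccccc2)COC1=O)[C@@H](c1cc(CC=C)cc(OC)c1OCC=C)[C@H](OB(CCCC)CCCC)c1ccc(OCc2ccccc2)c(OC)c1 | intermediate
13 | (S)-4-benzyl-3-[(2S,3S)-2-[5-allyl-2-(allyloxy)-3-methoxyphenyl]-3-[4-(benzyloxy)-3-methoxyphenyl]-3-hydroxypropanoyl]-1,3-oxazolidin-2-one | O=C(N1[C@@H](Cc2ccccc2)COC1=O)[C@@H](c1cc(CC=C)cc(OC)c1OCC=C)[C@H](O)c1ccc(OCc2ccccc2)c(OC)c1 | intermediate
14 | (1S,2R)-2-[5-allyl-2-(allyloxy)-3-methoxyphenyl]-1-[4-(benzyloxy)-3-methoxyphenyl]propane-1,3-diol | OC[C@@H](c1cc(CC=C)cc(OC)c1OCC=C)[C@H](O)c1ccc(OCc2ccccc2)c(OC)c1 | intermediate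
15 | (1S,2R)-2-(5-allyl-2-hydroxy-3-methoxyphenyl)-1-[4-(benzyloxy)-3-methoxyphenyl]propane-1,3-diol | OC[C@@H](c1cc(CC=C)cc(OC)c1O)[C@H](O)c1ccc(OCc2ccccc2)c(OC)c1 | intermediate
16 | [(2S,3R)-5-allyl-2-[4-(benzyloxy)-3-methoxyphenyl]-7-methoxy-2,3-dihydro-1-benzofuran-3-yl]methanol | COc1cc([C@H]2Oc3c(OC)cc(CC=C)cc3[C@@H]2CO)ccc1OCc1ccccc1 | intermediate
17 | (2S,3R)-5-allyl-3-[(benzyloxy)methyl]-2-[4-(benzyloxy)-3-methoxyphenyl]-7-methoxy-2,3-dihydro-1-benzofuran | COc1cc([C@H]2Oc3c(OC)cc(CC=C)cc3[C@@H]2COCc2ccccc2)ccc1OCc1ccccc1 | intermediate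
18 | B-alkyl-9-borabicyclo[3.3.1]nonane adduct of 17 (not isolated) | COc1cc([C@H]2Oc3c(OC)cc(CCCB4C5CCCC4CCC5)cc3[C@@H]2COCc2ccccc2)ccc1OCc1ccccc1 | intermediate
19 | 3-[(2S,3R)-3-[(benzyloxy)methyl]-2-[4-(benzyloxy)-3-methoxyphenyl]-7-methoxy-2,3-dihydro-1-benzofuran-5-yl]propan-1-ol | COc1cc([C@H]2Oc3c(OC)cc(CCCO)cc3[C@@H]2COCc2ccccc2)ccc1OCc1ccccc1 | intermediate
20 | pyridinium 3-[(2S,3R)-3-[(benzyloxy)methyl]-2-[4-(benzyloxy)-3-methoxyphenyl]-7-methoxy-2,3-dihydro-1-benzofuran-5-yl]propyl sulfate (not isolated) | COc1cc([C@H]2Oc3c(OC)cc(CCCOS(=O)(=O)[O-])cc3[C@@H]2COCc2ccccc2)ccc1OCc1ccccc1.c1cc[nH+]cc1 | intermediate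
21 | sodium 3-[(2S,3R)-3-[(benzyloxy)methyl]-2-[4-(benzyloxy)-3-methoxyphenyl]-7-methoxy-2,3-dihydro-1-benzofuran-5-yl]propyl sulfate | COc1cc([C@H]2Oc3c(OC)cc(CCCOS(=O)(=O)[O-])cc3[C@@H]2COCc2ccccc2)ccc1OCc1ccccc1.[Na+] | intermediate
22 | sodium 3-[(2S,3R)-2-(4-hydroxy-3-methoxyphenyl)-3-(hydroxymethyl)-7-methoxy-2,3-dihydro-1-benzofuran-5-yl]propyl sulfate (not isolated) | COc1cc([C@H]2Oc3c(OC)cc(CCCOS(=O)(=O)[O-])cc3[C@@H]2CO)ccc1O.[Na+] | intermediate
23 | 3-[(2S,3R)-2-(4-hydroxy-3-methoxyphenyl)-3-(hydroxymethyl)-7-methoxy-2,3-dihydro-1-benzofuran-5-yl]propyl hydrogen sulfate | COc1cc([C@H]2Oc3c(OC)cc(CCCOS(=O)(=O)O)cc3[C@@H]2CO)ccc1O | target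

**Totals and risks**

Total step count: 13. Longest linear sequence: 13 steps (1 → 23); compounds 7 and 10 are bought.

Steps most likely to fail:

Step 1. The guaiacol-type methoxy group can tie up MgCl2 and make the formylation sluggish. Fallback, setting out from 1 and coming back at 2: heat eugenol 1 with PhB(OH)2, (CH2O)n and catalytic propanoic acid in toluene (Dean–Stark) so that the boronate templates an ortho-hydroxymethylation, giving 6-allyl-8-methoxy-2-phenyl-4H-1,3,2-benzodioxaborinine F1. Boronate exchange with propane-1,3-diol releases 4-allyl-2-(hydroxymethyl)-6-methoxyphenol F2, and MnO2 in CH2Cl2 oxidises the benzylic alcohol to aldehyde 2.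

Step 6. The stabilised arylacetyl boron enolate may add slowly and reversibly to the electron-rich aldehyde, eroding yield or diastereoselectivity. Fallback, setting out from 6 and coming back at 14: couple acid 6 with (S)-4-benzyl-1,3-thiazolidine-2-thione (EDC·HCl, DMAP, CH2Cl2) to give (S)-2-[5-allyl-2-(allyloxy)-3-methoxyphenyl]-1-(4-benzyl-2-thioxo-1,3-thiazolidin-3-yl)ethan-1-one F3. Treat it with TiCl4, iPr2NEt and N-methyl-2-pyrrolidinone in CH2Cl2 at 0 °C to form the more reactive chlorotitanium Z-enolate F4, and add aldehyde 10. This passes through the trichlorotitanium aldolate F5 to the same-sense (2S,3S) syn adduct, the N-acyl thiazolidinethione aldol F6. NaBH4 in THF/EtOH at 0 °C cleaves the thiazolidinethione directly and delivers diol 14.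

Step 13. The primary alkyl benzyl ether cleaves slowly on the sulfate salt, and long exposure risks hydrogenolysis of the ring benzylic C2–O bond. Fallback, setting out from 16 and coming back at 22:
- Acetylate 16 (Ac2O, pyridine, DMAP) to [(2S,3R)-5-allyl-2-[4-(benzyloxy)-3-methoxyphenyl]-7-methoxy-2,3-dihydro-1-benzofuran-3-yl]methyl acetate F7.
- Hydroborate with 9-BBN to the B-alkyl-9-borabicyclo[3.3.1]nonane adduct F8 and oxidise mildly with NaBO3·4H2O to the 3-hydroxypropyl acetate F9.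
- Sulfate with SO3·pyridine to the pyridinium sulfate acetate F10 and exchange with NaHCO3 to the sodium sulfate acetate F11.
- Run a short hydrogenolysis (H2, Pd/C) that only has to cleave the fast-reacting phenolic benzyl ether, giving the phenolic sodium sulfate acetate F12.
- Remove the acetate with catalytic NaOMe in MeOH to reach sodium salt 22, which is protonated as in step 13.

**Further compounds**

F1 | step 1 | 6-allyl-8-methoxy-2-phenyl-4H-1,3,2-benzodioxaborinine | C=CCc1cc(OC)c2OB(c3ccccc3)OCc2c1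
F2 | step 1 | 4-allyl-2-(hydroxymethyl)-6-methoxyphenol | C=CCc1cc(CO)c(O)c(OC)c1
F3 | step 6 | (S)-2-[5-allyl-2-(allyloxy)-3-methoxyphenyl]-1-(4-benzyl-2-thioxo-1,3-thiazolidin-3-yl)ethan-1-one | C=CCOc1c(CC(=O)N2[C@@H](Cc3ccccc3)CSC2=S)cc(CC=C)cc1OC
F4 | step 6 | chlorotitanium Z-enolate of F3 | Cl[Ti](Cl)(Cl)O/C(=C\c1cc(CC=C)cc(OC)c1OCC=C)N1[C@@H](Cc2ccccc2)CSC1=S
F5 | step 6 | trichlorotitanium aldolate of F6 | S=C1SC[C@H](Cc2ccccc2)N1C(=O)[C@@H](c1cc(CC=C)cc(OC)c1OCC=C)[C@H](O[Ti](Cl)(Cl)Cl)c1ccc(OCc2ccccc2)c(OC)c1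
F6 | step 6 | (2S,3S)-2-[5-allyl-2-(allyloxy)-3-methoxyphenyl]-3-[4-(benzyloxy)-3-methoxyphenyl]-1-[(S)-4-benzyl-2-thioxo-1,3-thiazolidin-3-yl]-3-hydroxypropan-1-one | S=C1SC[C@H](Cc2ccccc2)N1C(=O)[C@@H](c1cc(CC=C)cc(OC)c1OCC=C)[C@H](O)c1ccc(OCc2ccccc2)c(OC)c1
F7 | step 13 | [(2S,3R)-5-allyl-2-[4-(benzyloxy)-3-methoxyphenyl]-7-methoxy-2,3-dihydro-1-benzofuran-3-yl]methyl acetate | COc1cc([C@H]2Oc3c(OC)cc(CC=C)cc3[C@@H]2COC(C)=O)ccc1OCc1ccccc1
F8 | step 13 | B-alkyl-9-borabicyclo[3.3.1]nonane adduct of F7 | COc1cc([C@H]2Oc3c(OC)cc(CCCB4C5CCCC4CCC5)cc3[C@@H]2COC(C)=O)ccc1OCc1ccccc1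
F9 | step 13 | [(2S,3R)-2-[4-(benzyloxy)-3-methoxyphenyl]-5-(3-hydroxypropyl)-7-methoxy-2,3-dihydro-1-benzofuran-3-yl]methyl acetate | COc1cc([C@H]2Oc3c(OC)cc(CCCO)cc3[C@@H]2COC(C)=O)ccc1OCc1ccccc1
F10 | step 13 | pyridinium 3-[(2S,3R)-3-(acetoxymethyl)-2-[4-(benzyloxy)-3-methoxyphenyl]-7-methoxy-2,3-dihydro-1-benzofuran-5-yl]propyl sulfate | COc1cc([C@H]2Oc3c(OC)cc(CCCOS(=O)(=O)[O-])cc3[C@@H]2COC(C)=O)ccc1OCc1ccccc1.c1cc[nH+]cc1
F11 | step 13 | sodium 3-[(2S,3R)-3-(acetoxymethyl)-2-[4-(benzyloxy)-3-methoxyphenyl]-7-methoxy-2,3-dihydro-1-benzofuran-5-yl]propyl sulfate | COc1cc([C@H]2Oc3c(OC)cc(CCCOS(=O)(=O)[O-])cc3[C@@H]2COC(C)=O)ccc1OCc1ccccc1.[Na+]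
F12 | step 13 | sodium 3-[(2S,3R)-3-(acetoxymethyl)-2-(4-hydroxy-3-methoxyphenyl)-7-methoxy-2,3-dihydro-1-benzofuran-5-yl]propyl sulfate | COc1cc([C@H]2Oc3c(OC)cc(CCCOS(=O)(=O)[O-])cc3[C@@H]2COC(C)=O)ccc1O.[Na+]
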